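**Retrosynthetic overview**
1. Structural feature: number the cyclopentane C1 (quaternary, bearing aryl and CH3), C2 (CH–CH3), C3 (C=CHBr), C4H2 and C5H2. The C1 methyl and the C2 hydrogen lie on the same ring face, so both are read as the two ends of one CH2 that once bridged C1 and C2 in a bicyclo[3.1.0]hexane.
2. Endgame disconnections: the aryl C–Br para to OH (bromination of the free phenol), the phenol O–H (from a MOM ether), and C3=CHBr (Wittig bromomethylenation of a C3 ketone).
3. The C3 ketone comes from a 5-aryl-1-methylbicyclo[3.1.0]hexan-2-one by reductive scission of the C2–CH2 bond and face-selective enolate protonation. The cyclopropane comes from CH2I2 and the C1=C2 alkene of a (3R)-cyclopentenol, with the C3 hydroxyl steering the zinc carbenoid.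
4. The cyclopentenol comes from the 3-aryl-2-methylcyclopentenone by CBS reduction. That enone is assembled from an aryllithium and the isobutyl vinylogous ester of 2-methylcyclopentane-1,3-dione.
5. Ring order: the benzene and cyclopentane rings are bought. The only ring made is the cyclopropane (step 5), which is opened again in step 7.

Key step: step 5

Remark: the phenol oxygen is carried as a methoxymethyl (MOM) ether rather than a methyl ether. A final BBr3 or hot thiolate demethylation would endanger the phenol/alkene pair (acid-induced cyclisation) and the vinyl bromide. The atom labels C1–C5 defined above are used throughout.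

**Step 1**
Reactants: 1 2-bromo-5-methylphenol
Product: 2 1-bromo-2-(methoxymethoxy)-4-methylbenzene
Conditions: NaH (1.2 equiv), MOMCl (1.2 equiv), DMF, 0 °C to rt
Reagents that add atoms: chloromethyl methyl ether, COCCl
Why: Williamson-type O-alkylation of the sodium phenoxide with the reactive chloromethyl ether should be clean, and the acetal tolerates organolithium, borane, zinc carbenoid, dissolving metal and ylide yet can later be removed without protic acid.

**Step 2**
Reactants: 3 2-methylcyclopentane-1,3-dione
Product: 4 2-methyl-3-(2-methylpropoxy)cyclopent-2-en-1-one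
Conditions: 2-methylpropan-1-ol (3 equiv), p-toluenesulfonic acid monohydrate (2 mol %), toluene, reflux, Dean–Stark trap
Reagents that add atoms: 2-methylpropan-1-ol, CC(C)CO
Why: Acid-catalysed vinylogous esterification of the enolised, symmetric 1,3-dione with azeotropic removal of water can give only one enol ether and is the standard entry to a Stork–Danheiser electrophile.

**Step 3**
Reactants: 2 1-bromo-2-(methoxymethoxy)-4-methylbenzene; 4 2-methyl-3-(2-methylpropoxy)cyclopent-2-en-1-one
Product: 7 3-[2-(methoxymethoxy)-4-methylphenyl]-2-methylcyclopent-2-en-1-one, via aryllithium 5 (not isolated), via tertiary lithium alkoxide 6 (not isolated)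
Conditions: 2, n-BuLi (1.05 equiv), THF, −78 °C, 30 min; 4, −78 to 0 °C; then 0.5 M aq HCl, 0 °C to rt, 30 min
Reagents that add atoms: water, O (supplies the new carbonyl oxygen); n-butyllithium, CCCC[Li] (lithium held only in intermediates 5 and 6)
Why: Bromine–lithium exchange, 1,2-addition to the vinylogous ester and acid-induced hydrolysis with allylic transposition (Stork–Danheiser sequence) should place the aryl group on the β-carbon (future C1) next to the methyl-bearing C2, and cold dilute acid is too weak to cleave the aryl MOM acetal.

**Step 4**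
Reactants: 7 3-[2-(methoxymethoxy)-4-methylphenyl]-2-methylcyclopent-2-en-1-one
Product: 8 (1R)-3-[2-(methoxymethoxy)-4-methylphenyl]-2-methylcyclopent-2-en-1-ol
Conditions: (3aS)-1-methyl-3,3-diphenyltetrahydro-1H,3H-pyrrolo[1,2-c][1,3,2]oxazaborole [(S)-Me-CBS, 10 mol %], BH3·SMe2 (1.0 equiv), THF, −20 °C, slow addition of 7; MeOH quench, neutral work-up
Reagents that add atoms: none
Why: In this Corey–Bakshi–Shibata reduction the α-methyl-substituted alkenyl arm acts as the large group and C4H2 as the small one, so the (S)-catalyst should deliver hydride to give the (R)-carbinol at C3, while the tetrasubstituted alkene is too hindered to be hydroborated.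

**Step 5**
Reactants: 8 (1R)-3-[2-(methoxymethoxy)-4-methylphenyl]-2-methylcyclopent-2-en-1-ol; 9 diiodomethane
Product: 11 (1S,2R,5S)-5-[2-(methoxymethoxy)-4-methylphenyl]-1-methylbicyclo[3.1.0]hexan-2-ol (cyclopropane CH2 syn to OH), via ethylzinc alkoxide 10 (not isolated)
Conditions: Et2Zn (4 equiv) added to 8, CH2Cl2, −20 °C; then CH2I2 (8 equiv), −20 °C to rt; sat. aq NH4Cl
Reagents that add atoms: diiodomethane (9), ICI; diethylzinc, CC[Zn]CC (ethylzinc held only in intermediate 10)
Why: Et2Zn first converts 8 into the ethylzinc alkoxide 10, which binds Zn(CH2I)2 and passes one methylene to the C1=C2 alkene through the concerted butterfly transition state of a hydroxyl-directed Simmons–Smith cyclopropanation (Furukawa variant), a reaction well known for substituted cyclopent-2-en-1-ols. The three-membered ring closes in one suprafacial [2+1] event that forms the C1–CH2 bond (kept, the future quaternary methyl) and the C2–CH2 bond (temporary). Both new stereocentres, C1 and C2, are controlled by the C3 carbinol centre, because the oxygen-bound carbenoid can reach only the alkene face that carries the oxygen, and their cis relation follows from the concerted addition. The step needs facial selectivity and sufficient reactivity at a tetrasubstituted alkene: the rigid five-membered ring holding O–Zn over one face secures the first, and the electron-rich aryl- and alkyl-substituted double bond together with the intramolecular delivery secures the second. Forming the alkoxide before the carbenoid is generated protects the ionisable allylic, styrenyl C–O bond from free ZnI2, and the arene and the MOM acetal are inert to the reagent.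

**Step 6**
Reactants: 11 (1S,2R,5S)-5-[2-(methoxymethoxy)-4-methylphenyl]-1-methylbicyclo[3.1.0]hexan-2-ol
Product: 12 (1S,5R)-5-[2-(methoxymethoxy)-4-methylphenyl]-1-methylbicyclo[3.1.0]hexan-2-one
Conditions: Dess–Martin periodinane (1.3 equiv), pyridine (3 equiv), CH2Cl2, 0 °C to rt
Reagents that add atoms: none
Why: Pyridine-buffered Dess–Martin oxidation converts the secondary carbinol into the ketone without acid that could ionise the aryl-substituted cyclopropylcarbinyl system, erasing the C3 stereocentre once it has served and leaving C1 and C2 untouched.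

**Step 7**
Reactants: 12 (1S,5R)-5-[2-(methoxymethoxy)-4-methylphenyl]-1-methylbicyclo[3.1.0]hexan-2-one
Product: 14 (2R,3R)-3-[2-(methoxymethoxy)-4-methylphenyl]-2,3-dimethylcyclopentan-1-one (C2 methyl cis to aryl), via lithium enolate 13 (not isolated)
Conditions: Li (about 2.2 equiv, to a just persistent blue colour), NH3(l)/THF 4:1, −78 °C, 10 min; solid NH4Cl in one portion, −78 °C; NH3 evaporated, pH 7 buffer work-up, used without delay
Reagents that add atoms: lithium, [Li] (held only in intermediate 13)
Why: This is a dissolving-metal reductive cleavage of a conjugated cyclopropyl ketone in which the external C2–CH2 bond of the rigid bicyclo[3.1.0]hexan-2-one lies parallel to the carbonyl π orbitals while the internal C1–C2 bond lies near their nodal plane, so two-electron reduction should break C2–CH2 despite the benzylic nature of C1, ammonia protonates the released CH2 terminus to the C1 methyl, enolate 13 shields the carbonyl from further reduction, the absence of an alcohol and the small lithium excess spare the arene, and irreversible cold protonation of 13 on the face carrying the small C1 methyl (anti to the ortho-substituted aryl group) should set C2 with its methyl cis to aryl.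

**Step 8**
Reactants: 14 (2R,3R)-3-[2-(methoxymethoxy)-4-methylphenyl]-2,3-dimethylcyclopentan-1-one; 15 (bromomethyl)triphenylphosphonium bromide
Product: 16 1-[(1R,2R,3E)-3-(bromomethylidene)-1,2-dimethylcyclopentyl]-2-(methoxymethoxy)-4-methylbenzene
Conditions: 15 (4.2 equiv), NaN(SiMe3)2 (4.0 equiv), THF, −78 °C, 1 h; then 14, −78 to 0 °C
Reagents that add atoms: (bromomethyl)triphenylphosphonium bromide (15), BrC[P+](c1ccccc1)(c1ccccc1)c1ccccc1.[Br-]
Why: Wittig bromomethylenation with Ph3P=CHBr, a halogen-stabilised ylide of lowered basicity, is known to convert α-branched, epimerisable cycloalkanones flanked by a quaternary carbon without loss of the α-configuration, the slight excess of salt over base leaves no free amide, and allylic 1,3-strain between bromine and the C2 substituents should favour the E isomer (Br cis to C4H2).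

**Step 9**
Reactants: 16 1-[(1R,2R,3E)-3-(bromomethylidene)-1,2-dimethylcyclopentyl]-2-(methoxymethoxy)-4-methylbenzene
Product: 18 2-[(1R,2R,3E)-3-(bromomethylidene)-1,2-dimethylcyclopentyl]-5-methylphenol, via aryl trimethylsilyl ether 17 (not isolated)
Conditions: Me3SiOTf (2 equiv), 2,2'-bipyridyl (3 equiv), MeCN, 0 °C to rt; then H2O, rt
Reagents that add atoms: trimethylsilyl trifluoromethanesulfonate, C[Si](C)(C)OS(=O)(=O)C(F)(F)F (Me3Si held only in intermediate 17)
Why: The silyl triflate–bipyridyl cleavage of aromatic MOM ethers exchanges the acetal for a silyl ether that water hydrolyses, and the weakly basic medium never offers a strong proton source, so the alkene is neither protonated nor trapped by the neighbouring phenol and the vinyl bromide is untouched.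

**Step 10**
Reactants: 18 2-[(1R,2R,3E)-3-(bromomethylidene)-1,2-dimethylcyclopentyl]-5-methylphenol
Product: 19 4-bromo-2-[(1R,2R,3E)-3-(bromomethylidene)-1,2-dimethylcyclopentyl]-5-methylphenol (target)
Conditions: N-bromosuccinimide (1.0 equiv), MeCN, −20 to 0 °C, dark
Reagents that add atoms: N-bromosuccinimide, O=C1CCC(=O)N1Br
Why: In this electrophilic aromatic bromination the free phenol ring is far more nucleophilic than the bromine-deactivated alkene, and the position para to OH (flanked only by the ring methyl) should win over the remaining ortho position squeezed between OH and CH3.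

**Compound list**
1 | 2-bromo-5-methylphenol | Cc1ccc(Br)c(O)c1 | starting material
2 | 1-bromo-2-(methoxymethoxy)-4-methylbenzene | COCOc1cc(C)ccc1Br | intermediate
3 | 2-methylcyclopentane-1,3-dione | CC1C(=O)CCC1=O | starting material
4 | 2-methyl-3-(2-methylpropoxy)cyclopent-2-en-1-one | CC1=C(OCC(C)C)CCC1=O | intermediate
5 | [2-(methoxymethoxy)-4-methylphenyl]lithium (formed in the flask) | COCOc1cc(C)ccc1[Li] | intermediate
6 | lithium 1-[2-(methoxymethoxy)-4-methylphenyl]-2-methyl-3-(2-methylpropoxy)cyclopent-2-en-1-olate, racemic (formed in the flask) | COCOc1cc(C)ccc1C1(O[Li])CCC(OCC(C)C)=C1C | intermediate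
7 | 3-[2-(methoxymethoxy)-4-methylphenyl]-2-methylcyclopent-2-en-1-one | COCOc1cc(C)ccc1C1=C(C)C(=O)CC1 | intermediate
8 | (1R)-3-[2-(methoxymethoxy)-4-methylphenyl]-2-methylcyclopent-2-en-1-ol | COCOc1cc(C)ccc1C1=C(C)[C@H](O)CC1 | intermediate
9 | diiodomethane | ICI | starting material
10 | ethylzinc alkoxide of 8 (formed in the flask) | COCOc1cc(C)ccc1C1=C(C)[C@H](O[Zn]CC)CC1 | intermediate
11 | (1S,2R,5S)-5-[2-(methoxymethoxy)-4-methylphenyl]-1-methylbicyclo[3.1.0]hexan-2-ol, cyclopropane syn to OH | COCOc1cc(C)ccc1[C@@]12C[C@]1(C)[C@H](O)CC2 | intermediate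
12 | (1S,5R)-5-[2-(methoxymethoxy)-4-methylphenyl]-1-methylbicyclo[3.1.0]hexan-2-one | COCOc1cc(C)ccc1[C@@]12C[C@]1(C)C(=O)CC2 | intermediate
13 | lithium (3R)-3-[2-(methoxymethoxy)-4-methylphenyl]-2,3-dimethylcyclopent-1-en-1-olate (formed in the flask) | COCOc1cc(C)ccc1[C@]1(C)CCC(O[Li])=C1C | intermediate
14 | (2R,3R)-3-[2-(methoxymethoxy)-4-methylphenyl]-2,3-dimethylcyclopentan-1-one, C2 methyl cis to aryl | COCOc1cc(C)ccc1[C@]1(C)CCC(=O)[C@@H]1C | intermediate
15 | (bromomethyl)triphenylphosphonium bromide | BrC[P+](c1ccccc1)(c1ccccc1)c1ccccc1.[Br-] | starting material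
16 | 1-[(1R,2R,3E)-3-(bromomethylidene)-1,2-dimethylcyclopentyl]-2-(methoxymethoxy)-4-methylbenzene | COCOc1cc(C)ccc1[C@]1(C)CC/C(=C\Br)[C@@H]1C | intermediate
17 | {2-[(1R,2R,3E)-3-(bromomethylidene)-1,2-dimethylcyclopentyl]-5-methylphenoxy}trimethylsilane (formed in the flask) | Cc1ccc([C@]2(C)CC/C(=C\Br)[C@@H]2C)c(O[Si](C)(C)C)c1 | intermediate
18 | 2-[(1R,2R,3E)-3-(bromomethylidene)-1,2-dimethylcyclopentyl]-5-methylphenol | Cc1ccc([C@]2(C)CC/C(=C\Br)[C@@H]2C)c(O)c1 | intermediate
19 | 4-bromo-2-[(1R,2R,3E)-3-(bromomethylidene)-1,2-dimethylcyclopentyl]-5-methylphenol | Cc1cc(O)c([C@]2(C)CC/C(=C\Br)[C@@H]2C)cc1Br | target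

**Total step count:** 10
**Longest linear sequence:** 9 (steps 1, 3, 4, 5, 6, 7, 8, 9, 10; the branch through step 2 is equally long)

**Three steps most likely to fail**

**Step 7.** What may go wrong:
- Enolate 13 may be protonated from the aryl face, possibly helped by lithium chelation to the MOM oxygens.
- C2 may equilibrate toward the more stable epimer during quench and isolation.
- Less likely, the internal benzylic cyclopropane bond may be cleaved instead of the external one. The detour given under step 5 bypasses that cleavage altogether.

The fallback sets C2–H by hydroboration instead of by a proton. It sets out from 12. The same lithium–ammonia cleavage is run, ammonia is evaporated, and enolate 13 is trapped in THF with excess PhNTf2 as (3R)-3-[2-(methoxymethoxy)-4-methylphenyl]-2,3-dimethylcyclopent-1-en-1-yl trifluoromethanesulfonate F1. Formate hydrogenolysis of the C–O bond [Pd(OAc)2, PPh3, HCO2H, n-Bu3N, DMF, 60 °C] should give the trisubstituted alkene 1-[(1R)-1,2-dimethylcyclopent-2-en-1-yl]-2-(methoxymethoxy)-4-methylbenzene F2. BH3·THF places boron on the less substituted C3 and hydrogen on C2, syn and on the face of the C1 methyl (anti to aryl). This gives the (3-aryl-2,3-dimethylcyclopentyl)borane F3. NaOH/H2O2 oxidises F3 with retention to (1R,2R,3R)-3-[2-(methoxymethoxy)-4-methylphenyl]-2,3-dimethylcyclopentan-1-ol F4. Dess–Martin periodinane/pyridine brings the material back to the route at 14.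

**Step 8.** What may go wrong:
- The basic ylide may enolise the hindered cyclopentanone, with epimerisation at C2.
- Addition may be slow.
- Control of the alkene geometry may be insufficient.

The fallback uses a non-basic olefination and fixes the geometry in a separate operation. It sets out from 14. Ramirez dibromoolefination (CBr4, PPh3, toluene, 80 °C) uses the essentially non-basic Ph3P=CBr2 and should give 1-[(1R,2R)-3-(dibromomethylidene)-1,2-dimethylcyclopentyl]-2-(methoxymethoxy)-4-methylbenzene F5. Bromine–lithium exchange with n-BuLi (1.0 equiv, THF/Et2O, −100 °C) is known to remove the sterically more compressed bromine, here the one cis to C2. This gives the bromo(lithio)methylidene carbenoid F6. MeOH at −100 °C protonates F6 with retention, and the route is rejoined at 16.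

**Step 5.** What may go wrong:
- Methylene transfer to the crowded tetrasubstituted alkene, flanked by a twisted ortho-substituted aryl group, may be sluggish.
- Zinc halides may ionise or dehydrate the allylic, styrenyl alcohol before cyclopropanation is complete.

The fallback transfers chirality from C3–O to C1 by a sigmatropic shift instead of by a carbenoid. It sets out from 8. Acetylation [Ac2O, pyridine, 4-(dimethylamino)pyridine] gives (1R)-3-[2-(methoxymethoxy)-4-methylphenyl]-2-methylcyclopent-2-en-1-yl acetate F7. LiN(i-Pr)2 and Me3SiCl (THF, −78 °C) give its trimethylsilyl ketene acetal F8. On warming to reflux, F8 undergoes the suprafacial Ireland–Claisen rearrangement to the trimethylsilyl ester F9, with the new C1–CH2 bond on the face that carried oxygen. Aqueous work-up gives [(1S)-1-[2-(methoxymethoxy)-4-methylphenyl]-2-methylcyclopent-2-en-1-yl]acetic acid F10. Coupling with 1-hydroxypyridine-2(1H)-thione (DCC, CH2Cl2, dark) gives the 2-thioxopyridin-1(2H)-yl ester F11. Barton decarboxylation of F11 (t-BuSH, visible light) turns the CH2CO2 group into the C1 methyl and delivers the alkene F2 described above. Hydroboration to F3, oxidation to F4 and Dess–Martin oxidation then return to the route at 14.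

**Further compounds**
F1 | step 7 | (3R)-3-[2-(methoxymethoxy)-4-methylphenyl]-2,3-dimethylcyclopent-1-en-1-yl trifluoromethanesulfonate | COCOc1cc(C)ccc1[C@]1(C)CCC(OS(=O)(=O)C(F)(F)F)=C1C
F2 | step 7 | 1-[(1R)-1,2-dimethylcyclopent-2-en-1-yl]-2-(methoxymethoxy)-4-methylbenzene | COCOc1cc(C)ccc1[C@]1(C)CCC=C1C
F3 | step 7 | (3-aryl-2,3-dimethylcyclopentyl)borane, boron on C3 and hydrogen on C2 both cis to the C1 methyl | COCOc1cc(C)ccc1[C@]1(C)CC[C@@H](B)[C@@H]1C
F4 | step 7 | (1R,2R,3R)-3-[2-(methoxymethoxy)-4-methylphenyl]-2,3-dimethylcyclopentan-1-ol | COCOc1cc(C)ccc1[C@]1(C)CC[C@@H](O)[C@@H]1C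
F5 | step 8 | 1-[(1R,2R)-3-(dibromomethylidene)-1,2-dimethylcyclopentyl]-2-(methoxymethoxy)-4-methylbenzene | COCOc1cc(C)ccc1[C@]1(C)CCC(=C(Br)Br)[C@@H]1C
F6 | step 8 | bromo(lithio)methylidene carbenoid, Li cis to C2 and Br cis to C4 | COCOc1cc(C)ccc1[C@]1(C)CC/C(=C(\Br)[Li])[C@@H]1C
F7 | step 5 | (1R)-3-[2-(methoxymethoxy)-4-methylphenyl]-2-methylcyclopent-2-en-1-yl acetate | COCOc1cc(C)ccc1C1=C(C)[C@H](OC(C)=O)CC1
F8 | step 5 | trimethylsilyl ketene acetal of F7 | COCOc1cc(C)ccc1C1=C(C)[C@H](OC(=C)O[Si](C)(C)C)CC1
F9 | step 5 | trimethylsilyl [(1S)-1-[2-(methoxymethoxy)-4-methylphenyl]-2-methylcyclopent-2-en-1-yl]acetate | COCOc1cc(C)ccc1[C@]1(CC(=O)O[Si](C)(C)C)CCC=C1C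
F10 | step 5 | [(1S)-1-[2-(methoxymethoxy)-4-methylphenyl]-2-methylcyclopent-2-en-1-yl]acetic acid | COCOc1cc(C)ccc1[C@]1(CC(=O)O)CCC=C1C
F11 | step 5 | 2-thioxopyridin-1(2H)-yl [(1S)-1-[2-(methoxymethoxy)-4-methylphenyl]-2-methylcyclopent-2-en-1-yl]acetate | COCOc1cc(C)ccc1[C@]1(CC(=O)ON2C=CC=CC2=S)CCC=C1C
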